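**Strategy.** The route cuts the bond between oxolane C2 and dioxane C6 (C7–C6 of the chain). These two carbons both bear oxygen, the ring O and the peroxide O, in a threo array, which maps onto a (Z)-alkene. The key step is a Wittig union of a C7–C26 γ-lactol, carrying the (Z,Z)-diene and C10, with a C1–C6 ylide carrying the enoate as its carboxylate. In one operation it forms C6=C7 with Z geometry and frees the C10 hydroxyl. A hydroxyl-directed Re(VII) syn-oxidative cyclisation then sets C7 and C6 and closes the oxolane, SN2 peroxidation inverts C6, and oxa-Michael closure gives the trans-dioxane.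

Key step: step 10

Remark: atoms are numbered along the fatty-acid chain (C1 = CO2H; dioxane C3 and C6; oxolane C7 and C10; diene C19–C22); tosylate 8, alkynol 3 and bromide 14 are taken as purchasable.

**Route**

Step 1
Reactants: 1 hex-1-yne
Product: 2 1-bromohex-1-yne
Conditions: NBS, AgNO3 (10 mol%), acetone, rt
Reagents that add atoms: N-bromosuccinimide, O=C1CCC(=O)N1Br
Why: Silver-catalysed electrophilic bromination of the terminal alkyne C–H gives the bromoalkyne partner needed for an unsymmetrical diyne.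

Step 2
Reactants: 2 1-bromohex-1-yne; 3 non-8-yn-1-ol
Product: 4 pentadeca-8,10-diyn-1-ol
Conditions: CuCl (5 mol%), NH2OH·HCl, n-BuNH2, H2O/Et2O, 0 °C → rt
Reagents that add atoms: none
Why: Cadiot–Chodkiewicz coupling of the copper acetylide of 3 with bromoalkyne 2 should give the unsymmetrical 1,3-diyne without homocoupling, and the free alcohol is tolerated.

Step 3
Reactants: 4 pentadeca-8,10-diyn-1-ol
Product: 6 (8Z,10Z)-pentadeca-8,10-dien-1-ol, via triborylated diene 5 (not isolated)
Conditions: Cy2BH (3.3 equiv; from BH3·SMe2, cyclohexene), THF, 0 °C; AcOH, 55 °C; then NaOH, H2O2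
Reagents that add atoms: none
Why: Hydroboration–protonolysis of a conjugated diyne: the hindered dialkylborane adds once, syn, to each triple bond and acetic acid replaces each C–B bond by C–H with retention, which should give the (Z,Z)-diene (the third equivalent is held by the hydroxyl and released on work-up).

Step 4
Reactants: 6 (8Z,10Z)-pentadeca-8,10-dien-1-ol
Product: 7 (8Z,10Z)-1-bromopentadeca-8,10-diene
Conditions: CBr4, PPh3, CH2Cl2, 0 °C
Reagents that add atoms: carbon tetrabromide, BrC(Br)(Br)Br
Why: Appel bromination converts the primary alcohol to the bromide under neutral conditions that should not isomerise the (Z,Z)-diene.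

Step 5
Reactants: 8 [(2S)-5-oxooxolan-2-yl]methyl 4-methylbenzenesulfonate
Product: 9 methyl 3-[(2S)-oxiran-2-yl]propanoate
Conditions: NaOMe (1.0 equiv), MeOH, 0 °C → rt
Reagents that add atoms: sodium methoxide, [Na+].[O-]C
Why: Lactone methanolysis followed by intramolecular Williamson displacement of the primary tosylate by the freed alkoxide gives the terminal epoxide; no bond to the stereocentre is broken, so its configuration is kept.

Step 6
Reactants: 7 (8Z,10Z)-1-bromopentadeca-8,10-diene; 9 methyl 3-[(2S)-oxiran-2-yl]propanoate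
Product: 12 (5R)-5-[(9Z,11Z)-hexadeca-9,11-dien-1-yl]oxolan-2-one, via Grignard reagent 10 (not isolated), via hydroxy ester 11 (not isolated)
Conditions: Mg, THF; CuI (10 mol%), 9, −40 °C; aq. NH4Cl; then p-TsOH (cat.), CH2Cl2, rt
Reagents that add atoms: none
Why: Copper-catalysed Grignard opening of the terminal epoxide at its CH2 carbon (SN2, ester untouched at −40 °C) and acid-catalysed lactonisation of the γ-hydroxy ester; the C10 stereocentre is carried unchanged from 9 (S becomes R only through CIP priorities).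

Step 7
Reactants: 12 (5R)-5-[(9Z,11Z)-hexadeca-9,11-dien-1-yl]oxolan-2-one
Product: 13 (5R)-5-[(9Z,11Z)-hexadeca-9,11-dien-1-yl]oxolan-2-ol (anomer mixture)
Conditions: DIBAL-H (1.1 equiv), CH2Cl2, −78 °C; Rochelle salt
Reagents that add atoms: none
Why: Partial reduction of a γ-lactone with DIBAL-H at −78 °C stops at the tetrahedral aluminate and should give the lactol, a masked 4-hydroxy aldehyde, without touching the diene.

Step 8
Reactants: 14 5-bromopent-1-ene; 15 acrylic acid
Product: 16 (2E)-6-bromohex-2-enoic acid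
Conditions: second-generation Ru benzylidene catalyst (H2IMes)(PCy3)Cl2Ru=CHPh (3 mol%), CH2Cl2, 40 °C
Reagents that add atoms: none
Why: Olefin cross-metathesis of a terminal alkene with acrylic acid should give the (E)-enoic acid selectively, with ethylene as the only by-product.

Step 9
Reactants: 16 (2E)-6-bromohex-2-enoic acid
Product: 17 [(4E)-5-carboxypent-4-en-1-yl]triphenylphosphonium bromide
Conditions: PPh3, MeCN, reflux
Reagents that add atoms: triphenylphosphine, c1ccc(cc1)P(c1ccccc1)c1ccccc1
Why: SN2 quaternisation of triphenylphosphine by the primary bromide gives the crystalline phosphonium salt.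

Step 10
Reactants: 17 [(4E)-5-carboxypent-4-en-1-yl]triphenylphosphonium bromide; 13 (5R)-5-[(9Z,11Z)-hexadeca-9,11-dien-1-yl]oxolan-2-ol
Product: 19 (2E,6Z,10R,19Z,21Z)-10-hydroxyhexacosa-2,6,19,21-tetraenoic acid, via carboxylate ylide 18 (not isolated)
Conditions: NaHMDS (2 equiv per 17), THF, 0 °C; then 13 (0.33 equiv), −78 °C → rt; 1 M HCl to pH 4
Reagents that add atoms: none
Why: Wittig olefination of a γ-lactol with a non-stabilised ω-carboxyalkylidene ylide, the reaction type used for the upper chain of prostaglandins: the lactol alkoxide opens to the 4-oxido aldehyde, the ylide adds through an early puckered [2+2] transition state to the cis-oxaphosphetane, and syn-cycloreversion releases triphenylphosphine oxide and the (6Z)-alkene. No ring is closed and no sp3 stereocentre is made; the stereogenic element set here is the Z double bond, controlled kinetically by lithium-free, low-temperature conditions, while C10 (R) is untouched. The step needs Z over E selectivity, because the alkene geometry alone decides erythro versus threo at C6/C7 in step 12, and it needs the ylide to attack the aldehyde and not its own enoate; carrying C1 as the carboxylate, a poor Michael acceptor, should secure the latter. The same operation unmasks the C10 hydroxyl five atoms from the new alkene, the array the later ring closure requires.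

Step 11
Reactants: 19 (2E,6Z,10R,19Z,21Z)-10-hydroxyhexacosa-2,6,19,21-tetraenoic acid
Product: 20 methyl (2E,6Z,10R,19Z,21Z)-10-hydroxyhexacosa-2,6,19,21-tetraenoate
Conditions: MeI, K2CO3, DMF, rt
Reagents that add atoms: iodomethane, CI
Why: SN2 O-alkylation of the carboxylate (carbonate does not deprotonate the secondary alcohol) gives the methyl ester needed later as Michael acceptor.

Step 12
Reactants: 20 methyl (2E,6Z,10R,19Z,21Z)-10-hydroxyhexacosa-2,6,19,21-tetraenoate
Product: 21 methyl (2E,6R)-6-hydroxy-6-[(2S,5R)-5-[(9Z,11Z)-hexadeca-9,11-dien-1-yl]oxolan-2-yl]hex-2-enoate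
Conditions: CF3CO2ReO3 (from Re2O7, TFAA), TFAA, CH2Cl2, 0 °C; aq. NaHCO3
Reagents that add atoms: trifluoroacetyl perrhenate, O=[Re](=O)(=O)OC(=O)C(F)(F)F
Why: Hydroxyl-directed Re(VII) syn-oxidative cyclisation: the C10 perrhenate ester adds its alkoxy O and one oxo O to the same face of the (Z)-C6=C7 bond, so the Z geometry gives the erythro C6–OH/C7–O pair and the 2,5-trans ring (7S) should follow from the pseudo-equatorial C10 chain in the cyclic transition state; only the alkene five atoms from the hydroxyl can react, so the diene and the electron-poor enoate should be left.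

Step 13
Reactants: 21 methyl (2E,6R)-6-hydroxy-6-[(2S,5R)-5-[(9Z,11Z)-hexadeca-9,11-dien-1-yl]oxolan-2-yl]hex-2-enoate
Product: 23 methyl (2E,6S)-6-hydroperoxy-6-[(2S,5R)-5-[(9Z,11Z)-hexadeca-9,11-dien-1-yl]oxolan-2-yl]hex-2-enoate, via triflate 22 (not isolated)
Conditions: Tf2O, 2,6-lutidine, CH2Cl2, −78 °C; then H2O2 (30 equiv), CsOH·H2O (1.5 equiv), DMF, 0 °C
Reagents that add atoms: hydrogen peroxide, OO
Why: Sulfonate activation and SN2 displacement by hydroperoxide anion (an α-effect nucleophile), as in displacements on carbohydrate-type secondary triflates flanked by C–O bonds, should install the C6 hydroperoxide with inversion (6R to 6S).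

Step 14
Reactants: 23 methyl (2E,6S)-6-hydroperoxy-6-[(2S,5R)-5-[(9Z,11Z)-hexadeca-9,11-dien-1-yl]oxolan-2-yl]hex-2-enoate
Product: 24 methyl 2-[(3S,6S)-6-[(2S,5R)-5-[(9Z,11Z)-hexadeca-9,11-dien-1-yl]oxolan-2-yl]-1,2-dioxan-3-yl]acetate
Conditions: Et2NH (0.5 equiv), CF3CH2OH, rt
Reagents that add atoms: none
Why: Intramolecular oxa-Michael addition (6-exo-trig) of the hydroperoxide to the (E)-enoate closes the 1,2-dioxane; a chair transition state with the oxolanyl group at C6 and the forming CH2CO2Me arm at C3 both equatorial, together with reversibility under amine catalysis, should favour the 3,6-trans (3S) isomer.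

Step 15
Reactants: 24 methyl 2-[(3S,6S)-6-[(2S,5R)-5-[(9Z,11Z)-hexadeca-9,11-dien-1-yl]oxolan-2-yl]-1,2-dioxan-3-yl]acetate
Product: 25 stolonic acid B, 2-[(3S,6S)-6-[(2S,5R)-5-[(9Z,11Z)-hexadeca-9,11-dien-1-yl]oxolan-2-yl]-1,2-dioxan-3-yl]acetic acid
Conditions: LiOH, THF/H2O, 0 °C; then cold 1 M HCl to pH 3–4
Reagents that add atoms: lithium hydroxide, [Li+].[OH-]
Why: Saponification of the methyl ester at 0 °C, conditions that dialkyl peroxides of this type should survive, followed by mild acidification gives the acid without touching any stereocentre.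

**Compound list**

1 | hex-1-yne | CCCCC#C | starting material
2 | 1-bromohex-1-yne | CCCCC#CBr | intermediate
3 | non-8-yn-1-ol | OCCCCCCCC#C | starting material
4 | pentadeca-8,10-diyn-1-ol | CCCCC#CC#CCCCCCCCO | intermediate
5 | dicyclohexyl{[(8Z,10Z)-9,10-bis(dicyclohexylboranyl)pentadeca-8,10-dien-1-yl]oxy}borane | CCCC/C=C(B(C1CCCCC1)C1CCCCC1)\C(B(C1CCCCC1)C1CCCCC1)=C/CCCCCCCOB(C1CCCCC1)C1CCCCC1 | intermediate
6 | (8Z,10Z)-pentadeca-8,10-dien-1-ol | CCCC/C=C\C=C/CCCCCCCO | intermediate
7 | (8Z,10Z)-1-bromopentadeca-8,10-diene | CCCC/C=C\C=C/CCCCCCCBr | intermediate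
8 | [(2S)-5-oxooxolan-2-yl]methyl 4-methylbenzenesulfonate | O=C1CC[C@@H](COS(=O)(=O)c2ccc(C)cc2)O1 | starting material
9 | methyl 3-[(2S)-oxiran-2-yl]propanoate | COC(=O)CC[C@H]1CO1 | intermediate
10 | [(8Z,10Z)-pentadeca-8,10-dien-1-yl]magnesium bromide | CCCC/C=C\C=C/CCCCCCC[Mg]Br | intermediate
11 | methyl (4R,13Z,15Z)-4-hydroxyicosa-13,15-dienoate | CCCC/C=C\C=C/CCCCCCCC[C@@H](O)CCC(=O)OC | intermediate
12 | (5R)-5-[(9Z,11Z)-hexadeca-9,11-dien-1-yl]oxolan-2-one | CCCC/C=C\C=C/CCCCCCCC[C@@H]1CCC(=O)O1 | intermediate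
13 | (5R)-5-[(9Z,11Z)-hexadeca-9,11-dien-1-yl]oxolan-2-ol (anomer mixture) | CCCC/C=C\C=C/CCCCCCCC[C@@H]1CCC(O)O1 | intermediate
14 | 5-bromopent-1-ene | C=CCCCBr | starting material
15 | acrylic acid | C=CC(=O)O | starting material
16 | (2E)-6-bromohex-2-enoic acid | OC(=O)/C=C/CCCBr | intermediate
17 | [(4E)-5-carboxypent-4-en-1-yl]triphenylphosphonium bromide | OC(=O)/C=C/CCC[P+](c1ccccc1)(c1ccccc1)c1ccccc1.[Br-] | intermediate
18 | sodium (2E)-6-(triphenyl-λ5-phosphanylidene)hex-2-enoate | [Na+].[O-]C(=O)/C=C/CCC=P(c1ccccc1)(c1ccccc1)c1ccccc1 | intermediate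
19 | (2E,6Z,10R,19Z,21Z)-10-hydroxyhexacosa-2,6,19,21-tetraenoic acid | CCCC/C=C\C=C/CCCCCCCC[C@@H](O)CC/C=C\CC/C=C/C(=O)O | intermediate
20 | methyl (2E,6Z,10R,19Z,21Z)-10-hydroxyhexacosa-2,6,19,21-tetraenoate | CCCC/C=C\C=C/CCCCCCCC[C@@H](O)CC/C=C\CC/C=C/C(=O)OC | intermediate
21 | methyl (2E,6R)-6-hydroxy-6-[(2S,5R)-5-[(9Z,11Z)-hexadeca-9,11-dien-1-yl]oxolan-2-yl]hex-2-enoate | CCCC/C=C\C=C/CCCCCCCC[C@@H]1CC[C@@H]([C@H](O)CC/C=C/C(=O)OC)O1 | intermediate
22 | methyl (2E,6R)-6-[(2S,5R)-5-[(9Z,11Z)-hexadeca-9,11-dien-1-yl]oxolan-2-yl]-6-[(trifluoromethanesulfonyl)oxy]hex-2-enoate | CCCC/C=C\C=C/CCCCCCCC[C@@H]1CC[C@@H]([C@H](OS(=O)(=O)C(F)(F)F)CC/C=C/C(=O)OC)O1 | intermediate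
23 | methyl (2E,6S)-6-hydroperoxy-6-[(2S,5R)-5-[(9Z,11Z)-hexadeca-9,11-dien-1-yl]oxolan-2-yl]hex-2-enoate | CCCC/C=C\C=C/CCCCCCCC[C@@H]1CC[C@@H]([C@@H](OO)CC/C=C/C(=O)OC)O1 | intermediate
24 | methyl 2-[(3S,6S)-6-[(2S,5R)-5-[(9Z,11Z)-hexadeca-9,11-dien-1-yl]oxolan-2-yl]-1,2-dioxan-3-yl]acetate | CCCC/C=C\C=C/CCCCCCCC[C@@H]1CC[C@@H]([C@@H]2CC[C@@H](CC(=O)OC)OO2)O1 | intermediate
25 | stolonic acid B | CCCC/C=C\C=C/CCCCCCCC[C@@H]1CC[C@@H]([C@@H]2CC[C@@H](CC(=O)O)OO2)O1 | target

**Step count.** Total: 15 steps. Longest linear sequence: 12 steps (steps 1–4, 6, 7, 10–15).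

**Steps most likely to fail**

Step 13. The secondary triflate next to the ring oxygen may eliminate or ionise with participation of the oxolane oxygen (ring expansion), and hydroperoxide anion may attack the ester or be alkylated twice, so that inversion at C6 is not clean. Fallback: the route sets out again from alcohol 21 through triflate 22, which would be displaced by the caesium salt of 2-methoxypropan-2-yl hydroperoxide (CsOH·H2O, DMF, 0 °C), a mono-protected peroxide nucleophile that cannot be alkylated a second time. This should give the peroxyketal methyl (2E,6S)-6-[(2-methoxypropan-2-yl)peroxy]-6-(oxolan-2-yl)hex-2-enoate F1 with inversion. Unmasking with aqueous acetic acid in THF returns to hydroperoxide 23.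

Step 12. Ring closure may show poor facial selectivity (cis/trans oxolane mixture), trifluoroacetylation of the C10 hydroxyl may outrun perrhenate ester formation, or the acidic medium may isomerise the diene.

Step 10. The ylide may add to the enoate of another molecule or be quenched by the lactol faster than it olefinates, and Z selectivity may erode. Fallback: from lactol 13, Wittig reaction with the ylide of [3-(1,3-dioxolan-2-yl)propyl]triphenylphosphonium bromide (NaHMDS, THF, −78 °C), which carries no acceptor, would give the (Z)-alkenol acetal (3Z,7R,16Z,18Z)-1-(1,3-dioxolan-2-yl)tricosa-3,16,18-trien-7-ol F2. Acetal hydrolysis (PPTS, acetone/H2O) would give the hydroxy aldehyde (4Z,8R,17Z,19Z)-8-hydroxytetracosa-4,17,19-trienal F3, and Wittig reaction with methyl (triphenylphosphoranylidene)acetate (CH2Cl2, rt) returns to ester 20.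

Further compounds
F1 | step 13 | methyl (2E,6S)-6-[(2-methoxypropan-2-yl)peroxy]-6-[(2S,5R)-5-[(9Z,11Z)-hexadeca-9,11-dien-1-yl]oxolan-2-yl]hex-2-enoate | CCCC/C=C\C=C/CCCCCCCC[C@@H]1CC[C@@H]([C@@H](OOC(C)(C)OC)CC/C=C/C(=O)OC)O1
F2 | step 10 | (3Z,7R,16Z,18Z)-1-(1,3-dioxolan-2-yl)tricosa-3,16,18-trien-7-ol | CCCC/C=C\C=C/CCCCCCCC[C@@H](O)CC/C=C\CCC1OCCO1
F3 | step 10 | (4Z,8R,17Z,19Z)-8-hydroxytetracosa-4,17,19-trienal | CCCC/C=C\C=C/CCCCCCCC[C@@H](O)CC/C=C\CCC=O
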